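The earlier runs and the new flask were computed with constants of no real substance; scatter was added.

**Early split.** In the first hours G goes partly to Z and partly elsewhere. Z is 86.1% of the G spent at 1.50 h in the midnight run, charged with 0.035 M, but 39.4% at 1.33 h in the winter run, charged with 0.14 M. This share, the selectivity, is what I follow.

| flask | G | remark | time |
|---|---|---|---|
| midnight | 0.035 M | run made earlier |  |
| winter | 0.14 M | run made earlier |  |
| epsilon | 0.080 M |  | 25 h |
| gamma | 0.10 M |  | 25 h |
| beta | 0.050 M |  | 25 h |
| alpha | 0.025 M |  | 25 h |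
| eta | 0.030 M |  | 25 h |

| run | time / h | Z / % | G / % |
|---|---|---|---|
| midnight | 1.50 | 52.2 | 39.4 |
| midnight | 4.00 | 84.2 | 2.7 |
| midnight | 8.00 | 86.7 | 0.3 |
| midnight | 12.0 | 86.1 | 0 |
| midnight | 20.0 | 86.8 | 0 |
| winter | 1.33 | 15.7 | 60.2 |
| winter | 2.50 | 26.4 | 35.4 |
| winter | 5.00 | 43.6 | 6.0 |
| winter | 10.0 | 47.4 | 0 |
| winter | 20.0 | 47.9 | 0.6 |

(readings scatter by 0.3 percentage points)

- the flasks put in order of amount of Z, in percent of the G charged, best first, at 25 h (epsilon / gamma / beta / alpha / eta)
- the same order at 8.0 d (epsilon / gamma / beta / alpha / eta)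
- the amount of Z, in percent of the G charged of the flask you put first, at 25 h
- the amount of Z, in percent of the G charged of the flask you put last, at 25 h



**What matters.** I write each plateau as odds: the part of the charge not in Z over the part in Z. That gives 0.152 for midnight and 1.09 for winter.

Time comes first. Midnight Z reads 86.7% at 8.00 h and 86.8% at 20.0 h, and winter G reads 0% at 10.0 h, so I give time no weight and expect 25 h and 8.0 d to read alike.

Charge comes next. Between the two runs the odds grow 7.17 times, so I take them as a power of the charge, with the loss slope, the power that carries odds from one charge to another, 1.42.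

The exact reading comes last. Using the midnight reading 86.1% instead gives odds 0.161 and moves my alpha figure by 0.6 percentage points.

**My reckoning.** Odds climb with charge, so I rank the flasks by charge: alpha, eta, beta, epsilon, gamma, at both times. Alpha, at 0.025 M, gets odds 0.0943 and so Z 91.4%. Gamma, at 0.10 M, gets odds 0.675 and so Z 59.7%. That is a drop of 32 points.

**The forecast.** The forecast gives alpha > eta > beta > epsilon > gamma at 25 h and alpha > eta > beta > epsilon > gamma at 8.0 d, with 91% for alpha (range 88.5% to 94%) and 59% for gamma (range 54% to 63%), where I have 59.7%, and it says “Z looks stable”.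

**The result.** The flasks stand alpha > eta > beta > epsilon > gamma at 25 h and alpha > eta > beta > epsilon > gamma at 8.0 d, with alpha at 91.1% and gamma at 59.3%.

    2 G → J (k = 0.830 M⁻¹ h⁻¹)
    G + Z → D (k = 2.40 M⁻¹ h⁻¹)
    G → Z, rate k3*[G]/(1 + ([G]/sat3)) (17.0 mM, k = 1.30 h⁻¹)

**The neighbour.** Take alpha with its charge raised to 0.062 M and the time held. Carrying the midnight odds there with the slope 1.42 gives odds 0.342, so Z 74.5%. That flask ends with G at 0%, D at 15.2% and Z at 74.2%.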